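All constants stand for no real mixture.

You cannot stop L from meeting L, so turning every L into Q is not on offer; what you can choose is how much L stands beside the enzyme J while it works.

    J ⇌ E (K1 = 0.67, k1 = 6.42 × 10⁻⁴ min⁻¹)
    L.J → J + Q (k2 = 51.5 min⁻¹)
    2 L.J ⇌ L.J2, settled at all times (K3 = 4.6 × 10⁵ L mol⁻¹)
    2 L → L2 (k4 = 0.0205 L mol⁻¹ min⁻¹)
    L + J ⇌ L.J (K5 = 61 L mol⁻¹, k5 = 1.04 × 10⁵ L mol⁻¹ min⁻¹)

common to all: J 0.46 µM
- noon: L 13 mM; a single well-mixed tank run continuously and read at steady state, 8.0 d in it on average
- autumn: L 13 mM; everything together in a closed stirred flask, run for 8.0 d; time 8.0 d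
- dawn: L 13 mM (fed, over 6.40 d); all but L at the start; L goes in evenly over 6.40 d, the run ends at 8.0 d; time 8.0 d

- percent here means L units held: one L2 or L.J2 counts as two
- a doubled species enters its step squared and goes two at a time
- the stated concentrations are those of everything mixed, before any reaction; amounts are the same in each set-up
- the feed brings no volume worth counting
- run time (autumn): 8.0 d

* the set-up with the highest amount of Q at the outlet or at the end, in percent of the L put in ("none" if the first two lie within 2 percentage points) (noon / autumn / dawn / none)
* amount of Q at the outlet or at the end, in percent of the L put in, noon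
* amount of Q at the outlet or at the end, in percent of the L put in, autumn
* amount of Q at the outlet or at the end, in percent of the L put in, dawn

I reckon in fractions x of the L charge, and I hold J at its balance with E, a share 59.9 % of the catalyst. The return of L.J to L and J runs at 1700 min⁻¹, far faster than its step on to Q at 51.5 min⁻¹, so the enzyme is half-saturated at x = m = 1.30 (the Michaelis constant) and flat out uses L at v = 1.57 d⁻¹ of the charge.

The quantity to carry is the leak ratio, a selectivity: L passing into L2 over L passing into Q at the same moment. At full charge it is 1.12, and at x it is that times x(m+x)/(m+1). Of the L that reacts at x, the share 1/(1+ratio) becomes Q.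

In dawn the feed of 0.156 d⁻¹ is below v, so L stands where the enzyme takes the feed, x = 14.3 %. The ratio there is 0.101, which gives me 90.8 % Q.

In autumn x falls from full charge to nothing, and at x = 0.5 the ratio is 0.439. Simpson's weighted mean of the shares gives 70.8 %. Autumn's catalyst is charged as J, more of it than the share I held, so I expect that figure to fall low. I did not reckon noon.

The forecast chose dawn, with 85.6 % for noon, 73 % for autumn and 91.5 % for dawn, on the ground that "whichever set-up keeps L lowest wins".

The simulation gives 86.1 % for noon, 76.6 % for autumn and 91.5 % for dawn, so dawn is best.

In dawn at 3.94 d, L binds J 410 times as fast as it passes into L2 (forward step alone), and 2.93 % of L.J goes on to Q, which reads as a leak ratio of 0.0832, against 0.0871 reckoned from the 12.5 % of L standing at 4.00 d. In the neighbour of dawn charged with 52 mM of L, fed at 0.625 d⁻¹ of dawn's charge, enzyme and L2 together use L about as fast as that feed at a standing L of 6.50 mM, where the ratio 0.439 puts Q at 69.5 %, and that neighbour ended at 75.0 %.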